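**Plan**

Germacrane numbering is used. Ring A is C1–C10, ring B is O–C6–C7–C11–C12, C13 is the exocyclic methylene, C14 the ester carbon and C15 the methyl on C4.
Retrosynthesis: remove the C8 methacrylate and C13, lower the C12 lactone to a methyl lactol acetal, and open ring A at C1–C2. Then cut C1–C10 (formyl carbon), C8–C9 (acyl–zinc coupling) and C6–C7 (aldol).
Enabling feature: C1 is the β-carbon of the C10(C14) enoate inside ring A. C2 is a plain CH2, and its neighbour C3 sits on the C4=C5 olefin. C1 can therefore be the enol triflate carbon of an α-formyl ester, and C2 the boron-bearing end of a hydroborated C2=C3 vinyl group.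
Forward: the aldol joins dienal and imide (C6–C7) and ring B closes as the acetal. The chain grows at C8–C9 and then C10–C1, and ring A closes last at C1–C2. The lactone, C13 and the methacrylate follow.
Stereochemistry: C6 and C7 come from an Evans syn aldol with (S)-4-benzyloxazolidin-2-one, and C8 from a CBS reduction matched with the Felkin–Anh bias. The E C4=C5 bond comes from the commercial enynol. The ring-cis C1=C10 bond comes from an E-selective enol triflation carried through a stereoretentive coupling.

Key step: step 13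

Assumption: C12 in acetals 12–25 is drawn as the anomer with OMe trans to the C6 dienyl group; both anomers are expected and both serve because C12 becomes the lactone carbonyl, and C12 in 26, C10 in 22 and C11 in 29 and 30 are left undefined because they are labile or erased.

**Route**

Step 1
Reactants: 1 (E)-3-methylpent-2-en-4-yn-1-ol
Product: 2 (E)-3-methylpenta-2,4-dien-1-ol
Conditions: H2 (1 atm), Pd/CaCO3–Pb(OAc)2 (Lindlar type), quinoline, Et2O, 0 °C, stopped after 1 equiv H2
Reagents that add atoms: none
Why: Lindlar-type semihydrogenation, in which the lead- and quinoline-poisoned palladium surface binds the terminal alkyne far more strongly than the diene formed, so uptake can be stopped at the C2=C3 vinyl stage with the E C4=C5 bond untouched.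

Step 2
Reactants: 2 (E)-3-methylpenta-2,4-dien-1-ol
Product: 3 (E)-3-methylpenta-2,4-dienal
Conditions: MnO2, CH2Cl2, rt; filtered, concentrated cold, used at once
Reagents that add atoms: none
Why: MnO2 oxidation of an allylic (dienylic) alcohol is chemoselective, neutral and worked up by filtration only, which suits a volatile, polymerisable dienal and keeps the E geometry.

Step 3
Reactants: 4 methyl 4,4-dimethoxybutanoate
Product: 5 4,4-dimethoxybutanoic acid
Conditions: LiOH, THF/MeOH/H2O, rt; then 1 M HCl to pH 4–5, 0 °C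
Reagents that add atoms: lithium hydroxide, [Li+].[OH-]
Why: Ester saponification runs under base, to which the dimethyl acetal is inert, and the cold, mild acidification frees the acid without unmasking C12.

Step 4
Reactants: 5 4,4-dimethoxybutanoic acid; 6 (S)-4-benzyloxazolidin-2-one
Product: 8 (S)-4-benzyl-3-(4,4-dimethoxybutanoyl)oxazolidin-2-one, via mixed pivalic anhydride 7 (not isolated)
Conditions: PivCl, Et3N, THF, −20 °C; then 6, LiCl, −20 °C → rt
Reagents that add atoms: none
Why: N-acylation of an Evans oxazolidinone through a mixed pivalic anhydride (Et3N/LiCl variant) is acid-free, and the hindered pivaloyl carbonyl steers attack to the butanoyl carbonyl.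

Step 5
Reactants: 8 (S)-4-benzyl-3-(4,4-dimethoxybutanoyl)oxazolidin-2-one; 3 (E)-3-methylpenta-2,4-dienal
Product: 11 (S)-4-benzyl-3-[(2S,3R,4E)-2-(2,2-dimethoxyethyl)-3-hydroxy-5-methylhepta-4,6-dienoyl]oxazolidin-2-one, via Z-boron enolate 9 (not isolated), via boron aldolate 10 (not isolated)
Conditions: Bu2BOTf, Et3N, CH2Cl2, −78 → 0 °C; 3, −78 → 0 °C; then pH 7 buffer, MeOH, 30% H2O2, 0 °C
Reagents that add atoms: none
Why: Evans syn aldol addition, in which the Z-boron enolate adds 1,2 to the dienal through a chair Zimmerman–Traxler transition state on the face away from the benzyl group, setting C7 and C6 together in the syn (2S,3R) array that corresponds to 6R,7R of the target.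

Step 6
Reactants: 11 syn aldol adduct
Product: 12 (S)-4-benzyl-3-{(2R,3S,5S)-5-methoxy-2-[(1E)-2-methylbuta-1,3-dienyl]oxolane-3-carbonyl}oxazolidin-2-one
Conditions: pyridinium p-toluenesulfonate (cat.), 4 Å MS, CH2Cl2, rt
Reagents that add atoms: none
Why: Acid-catalysed transacetalisation, in which the C6 hydroxyl traps the C12 oxocarbenium ion in a 5-exo closure of ring B, the syn aldol array becomes the trans C6/C7 relationship, and the uncontrolled anomeric centre C12 is erased in step 15.

Step 7
Reactants: 12 acetal imide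
Product: 13 S-ethyl (2R,3S,5S)-5-methoxy-2-[(1E)-2-methylbuta-1,3-dienyl]oxolane-3-carbothioate
Conditions: EtSH (3 equiv), n-BuLi (0.3 equiv), THF, 0 °C → rt
Reagents that add atoms: ethanethiol, CCS
Why: Thiolate cleavage of an N-acyl oxazolidinone (transthioesterification) attacks the exocyclic carbonyl selectively, the weakly basic thiolate leaves C7 unepimerised, and the released oxazolidinide regenerates thiolate from the excess EtSH.

Step 8
Reactants: 13 thioester; 14 methyl 3-iodopropanoate
Product: 16 methyl 4-{(2R,3S,5S)-5-methoxy-2-[(1E)-2-methylbuta-1,3-dienyl]oxolan-3-yl}-4-oxobutanoate, via zinc homoenolate 15 (not isolated)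
Conditions: 14, Zn dust, THF, 35 °C; then 13, PdCl2(PPh3)2 (5 mol %), toluene/THF, rt
Reagents that add atoms: none
Why: Fukuyama coupling, in which zerovalent palladium formed from PdCl2(PPh3)2 inserts into the C8–S bond and the ester-stabilised zinc homoenolate transfers C9, giving the ketone without over-addition under neutral conditions that spare C7, the acetal and the diene.

Step 9
Reactants: 16 γ-keto ester
Product: 18 methyl (4R)-4-hydroxy-4-{(2R,3R,5S)-5-methoxy-2-[(1E)-2-methylbuta-1,3-dienyl]oxolan-3-yl}butanoate, via C8 catecholborate 17 (not isolated)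
Conditions: (S)-2-methyl-CBS-oxazaborolidine (0.5 equiv), catecholborane, toluene, −78 °C; MeOH quench; crude product taken on at once
Reagents that add atoms: none
Why: Corey–Bakshi–Shibata reduction, in which the (S)-oxazaborolidine treats the branched C7 side as the large group and gives 8R, a sense that coincides with Felkin–Anh attack anti to C6, while catecholborane at −78 °C touches neither diene nor ester and holds O8 as a non-nucleophilic borate until the quench.

Step 10
Reactants: 18 γ-hydroxy ester
Product: 19 methyl (4R)-4-(tert-butyldimethylsilyloxy)-4-{(2R,3S,5S)-5-methoxy-2-[(1E)-2-methylbuta-1,3-dienyl]oxolan-3-yl}butanoate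
Conditions: TBSOTf, 2,6-lutidine, CH2Cl2, −78 °C
Reagents that add atoms: tert-butyldimethylsilyl trifluoromethanesulfonate, CC(C)(C)[Si](C)(C)OS(=O)(=O)C(F)(F)F
Why: Silyl triflate silylation at −78 °C is faster than lactonisation of O8 onto C14 and too cold for lutidine/silyl triflate activation of the acetal.

Step 11
Reactants: 19 silyl ether ester; 20 methyl formate
Product: 22 methyl (4R)-4-(tert-butyldimethylsilyloxy)-2-formyl-4-{(2R,3S,5S)-5-methoxy-2-[(1E)-2-methylbuta-1,3-dienyl]oxolan-3-yl}butanoate, via lithium ester enolate 21 (not isolated)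
Conditions: LiN(iPr)2, THF, −78 °C; HCO2Me, −78 → −30 °C; AcOH
Reagents that add atoms: none
Why: Crossed Claisen condensation (α-formylation of an ester enolate with a formate), for which C10 is the only enolisable carbon because C12 is masked as an acetal, and the labile C10 centre created disappears in step 12.

Step 12
Reactants: 22 α-formyl ester
Product: 23 methyl (2E,4R)-4-(tert-butyldimethylsilyloxy)-4-{(2R,3S,5S)-5-methoxy-2-[(1E)-2-methylbuta-1,3-dienyl]oxolan-3-yl}-2-[(trifluoromethylsulfonyloxy)methylidene]butanoate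
Conditions: DBU, Tf2O, CH2Cl2, −78 °C
Reagents that add atoms: trifluoromethanesulfonic anhydride, O=S(=O)(OS(=O)(=O)C(F)(F)F)C(F)(F)F
Why: O-triflation of a 1,3-dicarbonyl enolate under non-chelating conditions, in which the amidinium counter-ion lets the enolate oxygen and the ester carbonyl adopt the dipole-opposed arrangement, so sulfonylation should give the E enol triflate with OTf trans to CO2Me and cis to C9.

Step 13
Reactants: 23 diene enol triflate
Product: 25 methyl (1(10)E,4E,6R,7S,8R,12S)-8-(tert-butyldimethylsilyloxy)-12-methoxy-6,12-epoxy-13-norgermacra-1(10),4-dien-14-oate, via C2 borane 24 (not isolated)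
Conditions: 9-BBN (1.3 equiv), THF, 0 °C → rt; then added over 12 h to PdCl2(dppf) (15 mol %), AsPh3 (30 mol %), Cs2CO3 (3 equiv), DMF/THF/H2O, 50 °C, final ca. 1 mM
Reagents that add atoms: none
Why: 9-BBN adds across the only monosubstituted olefin of 23, the C2=C3 vinyl end of the diene, with boron on the terminal C2, because the trisubstituted C4=C5 bond is too hindered and the triflyloxy enoate too electron-poor for this bulky borane. The divalent palladium of PdCl2(dppf) is reduced in the flask to zerovalent palladium, oxidative addition occurs at the C1–OTf bond, the hydroxyborate made from 24 by aqueous Cs2CO3 passes C2 to palladium, and reductive elimination joins C1 to C2. The closest known reaction type is the B-alkyl Suzuki–Miyaura macrocyclisation of 9-BBN adducts onto alkenyl triflates or iodides, and β-triflyloxy enoates are proven partners in the intermolecular version. Ring A closes through an eleven-membered palladacycle with C1=C10 ending endocyclic (formally a 10-endo closure at sp2 C1), and syringe-pump addition at millimolar concentration biases the system towards this closure over oligomerisation. No stereocentre is created; the stereochemical demand is retention of the E enol triflate geometry, which both organometallic steps at C1 respect, so C2 takes the place of OTf cis to C9 and the ring-cis olefin results. The acetal at C12 keeps O6 an ether oxygen instead of an allylic carboxylate, so zerovalent palladium finds no π-allyl ionisation pathway at C6.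

Step 14
Reactants: 25 macrocyclic lactol methyl acetal
Product: 26 methyl (1(10)E,4E,6R,7S,8R)-8-(tert-butyldimethylsilyloxy)-12-hydroxy-6,12-epoxy-13-norgermacra-1(10),4-dien-14-oate (lactol, C12 anomers)
Conditions: AcOH/THF/H2O, rt
Reagents that add atoms: water, O
Why: Mild aqueous acid hydrolysis of a 2-deoxyfuranoside-type methyl acetal runs through the ring oxocarbenium ion much faster than cleavage of the hindered secondary TBS ether, and the C12 anomer mixture is inconsequential.

Step 15
Reactants: 26 lactol
Product: 27 methyl (1(10)E,4E,6R,7S,8R)-8-(tert-butyldimethylsilyloxy)-12-oxo-6,12-epoxy-13-norgermacra-1(10),4-dien-14-oate (trans-fused 12,6-lactone)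
Conditions: Dess–Martin periodinane, CH2Cl2, 0 °C → rt
Reagents that add atoms: none
Why: Dess–Martin oxidation of a lactol to the lactone is near-neutral and leaves both trisubstituted olefins, the ester and the silyl ether untouched.

Step 16
Reactants: 27 lactone
Product: 29 11-(dimethylaminomethyl) lactone (Mannich base of 27; C11 epimers), via lithium lactone enolate 28 (not isolated)
Conditions: LiN(iPr)2, THF, −78 °C; CH2=NMe2+ I−, −78 °C → rt
Reagents that add atoms: N,N-dimethylmethyleneiminium iodide (Eschenmoser's salt), C=[N+](C)C.[I-]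
Why: Mannich-type aminomethylation of a lactone enolate with Eschenmoser's salt, for which C11 carries the only kinetically accessible acidic hydrogens (the enoate has no α-hydrogen and its γ-hydrogens at C2 lie trans to the ester), and the C11 centre formed, expected trans to C8, is erased in step 17.

Step 17
Reactants: 29 Mannich base
Product: 31 methyl (1(10)E,4E,6R,7S,8R)-8-(tert-butyldimethylsilyloxy)-12-oxo-6,12-epoxygermacra-1(10),4,11(13)-trien-14-oate (α-methylene lactone), via ammonium iodide 30 (not isolated)
Conditions: MeI, CH2Cl2/Et2O, rt; then aq NaHCO3, CH2Cl2, rt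
Reagents that add atoms: none
Why: Exhaustive methylation and Hofmann-type E1cB elimination of the β-ammonium lactone gives the exocyclic C11=C13 methylene under bicarbonate conditions too mild to disturb the lactone or the enoate.

Step 18
Reactants: 31 silyl ether
Product: 32 methyl (1(10)E,4E,6R,7R,8R)-8-hydroxy-12-oxo-6,12-epoxygermacra-1(10),4,11(13)-trien-14-oate
Conditions: HF·pyridine, pyridine, THF, 0 °C → rt
Reagents that add atoms: none
Why: Fluoride-mediated desilylation under buffered acidic conditions avoids an alkoxide at O8, so translactonisation to C12, lactonisation to C14 and oxa-Michael addition to C13 are not triggered.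

Step 19
Reactants: 32 C8 alcohol
Product: 33 methyl (1(10)E,4E,6R,7R,8R)-8-(methacryloyloxy)-12-oxo-6,12-epoxygermacra-1(10),4,11(13)-trien-14-oate (CNP0317149.1)
Conditions: methacrylic anhydride, Et3N, DMAP (cat.), CH2Cl2, 0 °C → rt
Reagents that add atoms: methacrylic anhydride, C=C(C)C(=O)OC(=O)C(C)=C
Why: DMAP-catalysed acylation of the secondary C8 alcohol with the anhydride proceeds with retention at C8 and completes the target.

**Compound list**

1 | (E)-3-methylpent-2-en-4-yn-1-ol | C#C/C(C)=C/CO | starting material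
2 | (E)-3-methylpenta-2,4-dien-1-ol | C=C/C(C)=C/CO | intermediate
3 | (E)-3-methylpenta-2,4-dienal | C=C/C(C)=C/C=O | intermediate
4 | methyl 4,4-dimethoxybutanoate | COC(=O)CCC(OC)OC | starting material
5 | 4,4-dimethoxybutanoic acid | OC(=O)CCC(OC)OC | intermediate
6 | (S)-4-benzyloxazolidin-2-one | O=C1N[C@@H](Cc2ccccc2)CO1 | starting material
7 | 4,4-dimethoxybutanoic pivalic anhydride | CC(C)(C)C(=O)OC(=O)CCC(OC)OC | intermediate
8 | (S)-4-benzyl-3-(4,4-dimethoxybutanoyl)oxazolidin-2-one | COC(OC)CCC(=O)N1C(=O)OC[C@@H]1Cc1ccccc1 | intermediate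
9 | (Z)-dibutylboron enolate of 8 | CCCCB(CCCC)O/C(=C\CC(OC)OC)N1C(=O)OC[C@@H]1Cc1ccccc1 | intermediate
10 | O6-dibutylboron aldolate of 11 | C=C/C(C)=C/[C@@H](OB(CCCC)CCCC)[C@H](CC(OC)OC)C(=O)N1C(=O)OC[C@@H]1Cc1ccccc1 | intermediate
11 | (S)-4-benzyl-3-[(2S,3R,4E)-2-(2,2-dimethoxyethyl)-3-hydroxy-5-methylhepta-4,6-dienoyl]oxazolidin-2-one | C=C/C(C)=C/[C@@H](O)[C@H](CC(OC)OC)C(=O)N1C(=O)OC[C@@H]1Cc1ccccc1 | intermediate
12 | (S)-4-benzyl-3-{(2R,3S,5S)-5-methoxy-2-[(1E)-2-methylbuta-1,3-dienyl]oxolane-3-carbonyl}oxazolidin-2-one | C=C/C(C)=C/[C@H]1O[C@H](OC)C[C@@H]1C(=O)N2C(=O)OC[C@@H]2Cc3ccccc3 | intermediate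
13 | S-ethyl (2R,3S,5S)-5-methoxy-2-[(1E)-2-methylbuta-1,3-dienyl]oxolane-3-carbothioate | C=C/C(C)=C/[C@H]1O[C@H](OC)C[C@@H]1C(=O)SCC | intermediate
14 | methyl 3-iodopropanoate | COC(=O)CCI | starting material
15 | (3-methoxy-3-oxopropyl)zinc iodide | COC(=O)CC[Zn]I | intermediate
16 | methyl 4-{(2R,3S,5S)-5-methoxy-2-[(1E)-2-methylbuta-1,3-dienyl]oxolan-3-yl}-4-oxobutanoate | C=C/C(C)=C/[C@H]1O[C@H](OC)C[C@@H]1C(=O)CCC(=O)OC | intermediate
17 | O8-catecholborate of 18 | C=C/C(C)=C/[C@H]1O[C@H](OC)C[C@@H]1[C@H](OB2Oc3ccccc3O2)CCC(=O)OC | intermediate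
18 | methyl (4R)-4-hydroxy-4-{(2R,3R,5S)-5-methoxy-2-[(1E)-2-methylbuta-1,3-dienyl]oxolan-3-yl}butanoate | C=C/C(C)=C/[C@H]1O[C@H](OC)C[C@@H]1[C@H](O)CCC(=O)OC | intermediate
19 | methyl (4R)-4-(tert-butyldimethylsilyloxy)-4-{(2R,3S,5S)-5-methoxy-2-[(1E)-2-methylbuta-1,3-dienyl]oxolan-3-yl}butanoate | C=C/C(C)=C/[C@H]1O[C@H](OC)C[C@@H]1[C@H](O[Si](C)(C)C(C)(C)C)CCC(=O)OC | intermediate
20 | methyl formate | COC=O | starting material
21 | lithium enolate of 19 (geometry inconsequential) | C=C/C(C)=C/[C@H]1O[C@H](OC)C[C@@H]1[C@H](O[Si](C)(C)C(C)(C)C)CC=C(OC)O[Li] | intermediate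
22 | α-formyl ester (C10 epimers and enol in equilibrium) | C=C/C(C)=C/[C@H]1O[C@H](OC)C[C@@H]1[C@H](O[Si](C)(C)C(C)(C)C)CC(C=O)C(=O)OC | intermediate
23 | (E)-enol triflate with C2=C3 vinyl diene (precursor of the key step) | C=C/C(C)=C/[C@H]1O[C@H](OC)C[C@@H]1[C@H](O[Si](C)(C)C(C)(C)C)C/C(C(=O)OC)=C\OS(=O)(=O)C(F)(F)F | intermediate
24 | C2 B-alkyl-9-borabicyclo[3.3.1]nonane from 23 | B1(C2CCCC1CCC2)CC/C(C)=C/[C@H]3O[C@H](OC)C[C@@H]3[C@H](O[Si](C)(C)C(C)(C)C)C/C(C(=O)OC)=C\OS(=O)(=O)C(F)(F)F | intermediate
25 | ten-membered dienoate fused to the lactol methyl acetal (6R,7S,8R,12S) | CC(C)(C)[Si](C)(C)O[C@@H]1C/C(C(=O)OC)=C\CC/C(C)=C/[C@H]2O[C@H](OC)C[C@@H]21 | intermediate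
26 | macrocyclic lactol (C12 anomers) | CC(C)(C)[Si](C)(C)O[C@@H]1C/C(C(=O)OC)=C\CC/C(C)=C/[C@H]2OC(O)C[C@@H]21 | intermediate
27 | macrocyclic trans-fused 12,6-lactone (6R,7S,8R) | CC(C)(C)[Si](C)(C)O[C@@H]1C/C(C(=O)OC)=C\CC/C(C)=C/[C@H]2OC(=O)C[C@@H]21 | intermediate
28 | lithium enolate of 27 | CC(C)(C)[Si](C)(C)O[C@@H]1C/C(C(=O)OC)=C\CC/C(C)=C/[C@H]2OC(O[Li])=C[C@@H]21 | intermediate
29 | 11-(dimethylaminomethyl) lactone (C11 epimers) | CC(C)(C)[Si](C)(C)O[C@@H]1C/C(C(=O)OC)=C\CC/C(C)=C/[C@H]2OC(=O)C(CN(C)C)[C@@H]21 | intermediate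
30 | 11-(trimethylammoniomethyl) lactone iodide | CC(C)(C)[Si](C)(C)O[C@@H]1C/C(C(=O)OC)=C\CC/C(C)=C/[C@H]2OC(=O)C(C[N+](C)(C)C)[C@@H]21.[I-] | intermediate
31 | 8-O-TBS α-methylene lactone (6R,7S,8R) | CC(C)(C)[Si](C)(C)O[C@@H]1C/C(C(=O)OC)=C\CC/C(C)=C/[C@H]2OC(=O)C(=C)[C@@H]21 | intermediate
32 | 8-hydroxy α-methylene lactone (6R,7R,8R) | O[C@@H]1C/C(C(=O)OC)=C\CC/C(C)=C/[C@H]2OC(=O)C(=C)[C@@H]21 | intermediate
33 | CNP0317149.1 (6R,7R,8R; 1(10)E ring-cis, 4E) | C=C(C)C(=O)O[C@@H]1C/C(C(=O)OC)=C\CC/C(C)=C/[C@H]2OC(=O)C(=C)[C@@H]21 | target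

**Step count**

Total step count: 19.
Longest linear sequence: 17 steps (steps 3–19 from 4). The branch from 1 through steps 1, 2 and 5–19 is equally long.

**Steps most likely to fail**

1. Step 13 (closure of ring A).
What may go wrong: oligomerisation through intermolecular coupling, hydrolysis of the vinylogous acyl triflate by the aqueous base, and protodeboronation. Any of these may outpace the slow transmetalation that has to bring C2 to palladium across a strained ten-membered transition structure.
Fallback, from 23 back to 25: the C1–C2 closure is kept, but C2 is handed to zinc and the ring is closed by a base-free, anhydrous intramolecular Negishi coupling. Et2BH (from BH3·SMe2 and Et3B) should hydroborate the vinyl group of 23 to the C2 diethylborane F1. Boron–zinc exchange with Et2Zn, followed by removal of the volatiles under vacuum, should give the bis(alkyl)zinc F2. Slow addition of F2 to PdCl2(dppf) in THF/NMP at millimolar dilution should then close ring A to 25.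

2. Step 12 (E-selective enol triflation).
What may go wrong: incomplete control of the enolate geometry would erode the E selectivity, and the Z isomer cannot deliver the ring-cis olefin. Adventitious triflic acid could also ionise the acetal.
Fallback, from 22 to 25: the sulfonylating system and the leaving group are changed. TsCl/N-methylimidazole/Et3N is a combination established for E-selective sulfonylation of α-formyl esters, and it should convert 22 into the (E)-enol tosylate F3. 9-BBN should then give the tosylate C2 borane F4. A B-alkyl Suzuki closure tuned for tosylates (Pd(OAc)2, SPhos, K3PO4, THF/H2O, high dilution) should lead to 25.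

3. Step 16 (aminomethylation at C11).
What may go wrong: transannular Michael addition of the free lithium enolate onto C1 of the enoate, or competing deprotonation elsewhere in ring A, may consume the enolate before it meets the iminium salt.
Fallback, from 27 to 29: the nucleophile is changed to a neutral one. LiN(iPr)2 is added to 27 premixed with Me3SiCl at −78 °C (in situ quench), which should trap the enolate at once as the trimethylsilyl ketene acetal F5. F5 should then react with Eschenmoser's salt in CH2Cl2 in a Mukaiyama-type Mannich reaction to give 29.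

**Further compounds**

F1 | step 13 | C2 diethylborane from 23 | CCB(CC)CC/C(C)=C/[C@H]1O[C@H](OC)C[C@@H]1[C@H](O[Si](C)(C)C(C)(C)C)C/C(C(=O)OC)=C\OS(=O)(=O)C(F)(F)F
F2 | step 13 | bis(alkyl)zinc from F1 | [Zn](CC/C(C)=C/[C@H]1O[C@H](OC)C[C@@H]1[C@H](O[Si](C)(C)C(C)(C)C)C/C(C(=O)OC)=C\OS(=O)(=O)C(F)(F)F)CC/C(C)=C/[C@H]2O[C@H](OC)C[C@@H]2[C@H](O[Si](C)(C)C(C)(C)C)C/C(C(=O)OC)=C\OS(=O)(=O)C(F)(F)F
F3 | step 12 | (E)-enol tosylate of 22 | C=C/C(C)=C/[C@H]1O[C@H](OC)C[C@@H]1[C@H](O[Si](C)(C)C(C)(C)C)C/C(C(=O)OC)=C\OS(=O)(=O)c2ccc(C)cc2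
F4 | step 12 | C2 B-alkyl-9-borabicyclo[3.3.1]nonane from F3 | B1(C2CCCC1CCC2)CC/C(C)=C/[C@H]3O[C@H](OC)C[C@@H]3[C@H](O[Si](C)(C)C(C)(C)C)C/C(C(=O)OC)=C\OS(=O)(=O)c4ccc(C)cc4
F5 | step 16 | trimethylsilyl ketene acetal of 27 | CC(C)(C)[Si](C)(C)O[C@@H]1C/C(C(=O)OC)=C\CC/C(C)=C/[C@H]2OC(O[Si](C)(C)C)=C[C@@H]21
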